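**Retrosynthetic overview**
- Target ⇒ trans-5-bromo-dihydrobenzofuran + (E)-propenyl boronate (Suzuki–Miyaura last; the acid-sensitive styrene is introduced after all cationic chemistry).
- trans-Bromide ⇒ cis-bromide by thermodynamic epimerisation of C2 only (C3 untouched).
- cis-Bromide ⇒ key step: Rh(II)-catalysed enantioselective intramolecular C–H insertion of an aryl/methyl donor/donor carbene into the ArCH2–O bond. This forms C2–C3 and the dihydrofuran ring, the only ring made (both benzene rings are bought), and sets both stereocentres.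
- Carbene precursor ⇒ free hydrazone of an O-(3,4,5-trimethoxybenzyl) acetophenone ⇒ 2'-hydroxy-3'-methoxyacetophenone (bromination, O-benzylation).
- Deliberately avoided: the biomimetic oxidative phenol/propenylarene [3+2] coupling (C3–C3a and C2–O), the obvious disconnection, which gives racemate.

Assumption: the Rh2(PTAD)4 enantiomer used is the one that delivers the 3R series in the C–H insertion; I could not confirm the sense of induction from memory, so it must be checked on the insertion product, and both catalyst enantiomers are equally available.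

**Step 1**
Reactants: 1 1-(2-hydroxy-3-methoxyphenyl)ethan-1-one (2'-hydroxy-3'-methoxyacetophenone)
Product: 2 1-(5-bromo-2-hydroxy-3-methoxyphenyl)ethan-1-one
Conditions: NBS (1.05 equiv), MeCN, 0 °C → rt
Reagents that add atoms: N-bromosuccinimide, O=C1CCC(=O)N1Br
Why: Electrophilic aromatic bromination (SEAr) goes to C5, the only position that is para to the phenol OH and meta to the acetyl group, as in the bromination of o-vanillin; no stereocentre.

**Step 2**
Reactants: 2 1-(5-bromo-2-hydroxy-3-methoxyphenyl)ethan-1-one; 3 5-(chloromethyl)-1,2,3-trimethoxybenzene (3,4,5-trimethoxybenzyl chloride)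
Product: 4 1-{5-bromo-3-methoxy-2-[(3,4,5-trimethoxyphenyl)methoxy]phenyl}ethan-1-one
Conditions: K2CO3, KI (cat.), DMF, 60 °C
Reagents that add atoms: none
Why: Williamson ether synthesis (SN2 of the phenoxide on a reactive benzylic chloride) installs the future C2 and its aryl group; no stereocentre.

**Step 3**
Reactants: 4 1-{5-bromo-3-methoxy-2-[(3,4,5-trimethoxyphenyl)methoxy]phenyl}ethan-1-one
Product: 5 (E)-{1-[5-bromo-3-methoxy-2-[(3,4,5-trimethoxyphenyl)methoxy]phenyl]ethylidene}hydrazine (free N–H hydrazone, used without storage)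
Conditions: N2H4·H2O (10 equiv), AcOH (cat.), EtOH, 80 °C
Reagents that add atoms: hydrazine (as monohydrate), NN
Why: Acid-catalysed condensation of the aryl methyl ketone with a large excess of hydrazine (hydrazone formation) gives the free hydrazone while suppressing the azine; the C=N geometry is irrelevant because it is lost in step 4.

**Step 4**
Reactants: 5 (E)-{1-[5-bromo-3-methoxy-2-[(3,4,5-trimethoxyphenyl)methoxy]phenyl]ethylidene}hydrazine
Product: 7 (2S,3R)-5-bromo-7-methoxy-3-methyl-2-(3,4,5-trimethoxyphenyl)-2,3-dihydro-1-benzofuran (2,3-cis), via diazoalkane 6 (not isolated)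
Conditions: MnO2 (8 equiv), CH2Cl2, 0 °C; filter; then Rh2(PTAD)4 (1 mol %, whichever enantiomer leads to the 3R series), CH2Cl2, −20 → 0 °C
Reagents that add atoms: none
Why: MnO2 dehydrogenates the hydrazone to the aryl methyl diazoalkane, whose Rh(II) donor/donor carbene undergoes enantioselective intramolecular 1,5 C–H insertion into the doubly activated (α-oxy, benzylic) O–CH2–Ar bond, a reaction type known for such hydrazone-derived carbenes and expected to outrun 1,2-hydride shift; the chiral carboxylate catalyst fixes C3 as R and the kinetic preference of this insertion gives the 2,3-cis ring (C2 = S).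

**Step 5**
Reactants: 7 (2S,3R)-5-bromo-7-methoxy-3-methyl-2-(3,4,5-trimethoxyphenyl)-2,3-dihydro-1-benzofuran
Product: 8 (2R,3R)-5-bromo-7-methoxy-3-methyl-2-(3,4,5-trimethoxyphenyl)-2,3-dihydro-1-benzofuran (2,3-trans)
Conditions: TfOH (10 mol %), HFIP/CH2Cl2 (1:4), 0 °C → rt
Reagents that add atoms: none
Why: Reversible acid-induced ionisation of the C2–O bond to the 4-methoxy-stabilised benzylic cation and reclosure by the tethered phenol (SN1-type epimerisation under thermodynamic control) converts the cis ether into the more stable trans isomer, inverting C2 to R while C3, at which no bond is broken, stays R.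

**Step 6**
Reactants: 8 (2R,3R)-5-bromo-7-methoxy-3-methyl-2-(3,4,5-trimethoxyphenyl)-2,3-dihydro-1-benzofuran; 9 4,4,5,5-tetramethyl-2-[(E)-prop-1-en-1-yl]-1,3,2-dioxaborolane
Product: 10 (2R,3R)-7-methoxy-3-methyl-5-[(E)-prop-1-en-1-yl]-2-(3,4,5-trimethoxyphenyl)-2,3-dihydro-1-benzofuran (target)
Conditions: Pd(dppf)Cl2 (5 mol %), K2CO3, 1,4-dioxane/H2O (4:1), 85 °C
Reagents that add atoms: none
Why: Suzuki–Miyaura cross-coupling of the aryl bromide with the (E)-alkenylboronate proceeds with retention of alkene geometry under mild base and does not touch the two sp3 stereocentres.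

**Compound list**
1 | 1-(2-hydroxy-3-methoxyphenyl)ethan-1-one | CC(=O)c1cccc(OC)c1O | starting material
2 | 1-(5-bromo-2-hydroxy-3-methoxyphenyl)ethan-1-one | CC(=O)c1cc(Br)cc(OC)c1O | intermediate
3 | 5-(chloromethyl)-1,2,3-trimethoxybenzene | COc1cc(CCl)cc(OC)c1OC | starting material
4 | 1-{5-bromo-3-methoxy-2-[(3,4,5-trimethoxyphenyl)methoxy]phenyl}ethan-1-one | CC(=O)c1cc(Br)cc(OC)c1OCc1cc(OC)c(OC)c(OC)c1 | intermediate
5 | (E)-{1-[5-bromo-3-methoxy-2-[(3,4,5-trimethoxyphenyl)methoxy]phenyl]ethylidene}hydrazine | C/C(=N\N)c1cc(Br)cc(OC)c1OCc1cc(OC)c(OC)c(OC)c1 | intermediate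
6 | 5-bromo-1-(1-diazoethyl)-3-methoxy-2-[(3,4,5-trimethoxyphenyl)methoxy]benzene | CC(=[N+]=[N-])c1cc(Br)cc(OC)c1OCc1cc(OC)c(OC)c(OC)c1 | intermediate
7 | (2S,3R)-5-bromo-7-methoxy-3-methyl-2-(3,4,5-trimethoxyphenyl)-2,3-dihydro-1-benzofuran (cis) | Brc1cc(OC)c2c(c1)[C@@H](C)[C@@H](c1cc(OC)c(OC)c(OC)c1)O2 | intermediate
8 | (2R,3R)-5-bromo-7-methoxy-3-methyl-2-(3,4,5-trimethoxyphenyl)-2,3-dihydro-1-benzofuran (trans) | Brc1cc(OC)c2c(c1)[C@@H](C)[C@H](c1cc(OC)c(OC)c(OC)c1)O2 | intermediate
9 | 4,4,5,5-tetramethyl-2-[(E)-prop-1-en-1-yl]-1,3,2-dioxaborolane | C/C=C/B1OC(C)(C)C(C)(C)O1 | starting material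
10 | (2R,3R)-7-methoxy-3-methyl-5-[(E)-prop-1-en-1-yl]-2-(3,4,5-trimethoxyphenyl)-2,3-dihydro-1-benzofuran | C/C=C/c1cc(OC)c2c(c1)[C@@H](C)[C@H](c1cc(OC)c(OC)c(OC)c1)O2 | target

**Step count:** 6 steps in total. Longest linear sequence: 6 steps (1 → 10).

**Steps most likely to fail, with fallbacks**

Step 4. Risks: 1,2-hydride shift of the aryl/methyl carbene to the 2-vinylarene, azine formation, or insufficient ee. The fallback sets out from 2 and comes back at 8, bypassing steps 2–5. It gives up carbene chemistry and builds the ring by a [4+1] annulation of an o-quinone methide with a chiral benzylic sulfonium ylide, which should give the trans ring directly.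
- NaBH4 (MeOH, 0 °C) reduces 2 to rac-4-bromo-2-(1-hydroxyethyl)-6-methoxyphenol F1.
- Sodium p-toluenesulfinate in aqueous HCO2H converts it into rac-4-bromo-2-methoxy-6-[1-(4-methylbenzenesulfonyl)ethyl]phenol F2.
- Separately, chloride 3, commercial (1S,4S,5S)-isothiocineole (C[C@H]1CC[C@H]2C[C@@H]1SC2(C)C) and NaBF4 (CH2Cl2/H2O, rt) give the S-exo salt (1S,4S,5S,6S)-4,7,7-trimethyl-6-[(3,4,5-trimethoxyphenyl)methyl]-6-thiabicyclo[3.2.1]octan-6-ium tetrafluoroborate F3.
- With Cs2CO3 in MeCN at 0 °C, F2 loses sulfinate to give (E)-4-bromo-6-ethylidene-2-methoxycyclohexa-2,4-dien-1-one F4, and F3 is deprotonated to the sulfonium ylide (3,4,5-trimethoxyphenyl)[(1S,4S,5S,6S)-4,7,7-trimethyl-6-thiabicyclo[3.2.1]octan-6-ium-6-yl]methanide F5.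
- 1,4-Addition of the ylide to the quinone methide and anti SN2 closure by the phenoxide (inversion at C2, sulfide released) give 8.
- Stabilised-ylide versions of this annulation are known and trans-selective, and isothiocineole benzylides are established in asymmetric epoxidation, but the combination is untested. The sulfide enantiomer and its SMILES stereodescriptors were derived from a hand-built conformational model, not recalled from the literature; the antipode is used if the sense proves reversed.

Step 5. Risks: the C2 cation can lose H-3 to give the stilbene (C3 scrambled on re-protonation) or alkylate an arene. The fallback sets out from 7 and comes back at 8, with no new compound. It epimerises C2 by a radical instead of a cationic path: reversible hydrogen-atom abstraction from the α-oxy, benzylic C2–H by a thiyl radical (methyl thioglycolate 20 mol %, AIBN, PhH, 80 °C). No C–O bond is broken, so elimination and Friedel–Crafts paths are closed; the thermodynamic trans isomer accumulates, and the less hydridic C3–H should be left alone.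

Step 3. Risks: azine formation or disproportionation of the free hydrazone of a hindered, electron-rich ketone. The fallback sets out from 4 and comes back at 7. It makes the diazoalkane by base-induced Bamford–Stevens fragmentation instead of oxidation. Ketone 4 and 2-(trifluoromethyl)benzenesulfonohydrazide (MeOH, 60 °C) give the bench-stable (E)-N'-{1-[5-bromo-3-methoxy-2-[(3,4,5-trimethoxyphenyl)methoxy]phenyl]ethylidene}-2-(trifluoromethyl)benzenesulfonohydrazide F6. NaH and then Rh2(PTAD)4 (the enantiomer that delivers the 3R series) in CH2Cl2 (−20 °C → rt) release 6 at low temperature, and insertion gives 7.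

**Further compounds**
F1 | step 4 | rac-4-bromo-2-(1-hydroxyethyl)-6-methoxyphenol | CC(O)c1cc(Br)cc(OC)c1O
F2 | step 4 | rac-4-bromo-2-methoxy-6-[1-(4-methylbenzenesulfonyl)ethyl]phenol | CC(c1cc(Br)cc(OC)c1O)S(=O)(=O)c1ccc(C)cc1
F3 | step 4 | (1S,4S,5S,6S)-4,7,7-trimethyl-6-[(3,4,5-trimethoxyphenyl)methyl]-6-thiabicyclo[3.2.1]octan-6-ium tetrafluoroborate | C[C@H]1CC[C@H]2C[C@@H]1[S@+](Cc3cc(OC)c(OC)c(OC)c3)C2(C)C.F[B-](F)(F)F
F4 | step 4 | (E)-4-bromo-6-ethylidene-2-methoxycyclohexa-2,4-dien-1-one | C/C=C1\C=C(Br)C=C(OC)C1=O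
F5 | step 4 | (3,4,5-trimethoxyphenyl)[(1S,4S,5S,6S)-4,7,7-trimethyl-6-thiabicyclo[3.2.1]octan-6-ium-6-yl]methanide | C[C@H]1CC[C@H]2C[C@@H]1[S@+]([CH-]c3cc(OC)c(OC)c(OC)c3)C2(C)C
F0 | step 5 | none | none
F6 | step 3 | (E)-N'-{1-[5-bromo-3-methoxy-2-[(3,4,5-trimethoxyphenyl)methoxy]phenyl]ethylidene}-2-(trifluoromethyl)benzenesulfonohydrazide | C/C(=N\NS(=O)(=O)c1ccccc1C(F)(F)F)c1cc(Br)cc(OC)c1OCc1cc(OC)c(OC)c(OC)c1
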